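**Plan**
- Ring B is cut at C2'-C3' and C5'-C6'. Ring B is mirror-symmetric about its C1'-C4' axis: C3', C4', C5' and their three oxygens are the skeleton of 1,3-dimethoxyacetone (its carbonyl becomes the free 4'-OH), and C2', C1', C6' are a malonaldehyde carried on C2 of ring C.
- The two formyl carbons are then cut from the 2-methyl carbon of a 2-methylchromone (bonds C1'-C2' and C1'-C6').
- Ring C is cut at C2-C3 and O1-C2 to an ortho-hydroxyacetophenone and ethyl acetate, and the acetyl and hydroxyl groups are taken off ring A to reach 1,2,3,4-tetramethoxybenzene.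
- Forward: ring A is bought fully methoxylated, ring C is closed in step 3, and ring B is built last from open-chain carbons in step 7.
- The target has no stereocentre; the E-enamine geometry of step 4 is lost in the vinamidinium of step 5.

Key step: step 7

Assumption: the chromonyl malonaldehyde is drawn as the dialdehyde although it should exist as its hydrogen-bonded enol; both forms are treated as one compound.

**Route**

Step 1
Reactants: 1 1,2,3,4-tetramethoxybenzene
Product: 4 2,3,4,5-tetramethoxyphenol, via aryllithium 2 (not isolated), via dimethyl arylboronate 3 (not isolated)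
Conditions: n-BuLi, TMEDA, THF, 0 °C; B(OMe)3, −78 °C to rt; AcOH, 30% aq. H2O2, 0 °C to rt
Reagents that add atoms: hydrogen peroxide, OO
Why: Methoxy-directed ortho-lithiation can only remove one of the two equivalent ring hydrogens, and borylation followed by peroxide oxidation of the aryl-boron bond (1,2-shift of the aryl group from boron to oxygen) is a standard one-pot arene hydroxylation, run here in acidic medium to spare the oxidation-prone phenol.

Step 2
Reactants: 4 2,3,4,5-tetramethoxyphenol
Product: 6 1-(2-hydroxy-3,4,5,6-tetramethoxyphenyl)ethan-1-one, via difluoroboron chelate 5 (not isolated)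
Conditions: BF3·OEt2, AcOH, 85 °C; then aq. NaOAc, 60 °C
Reagents that add atoms: acetic acid, CC(=O)O
Why: BF3-promoted C-acylation of a phenol with acetic acid (a Fries-type ortho-acylation) can only go to the one free ring position, which lies ortho to the hydroxyl, and the product is held as the BF2 chelate 5 until aqueous work-up releases 6 with all four methoxy groups intact.

Step 3
Reactants: 6 1-(2-hydroxy-3,4,5,6-tetramethoxyphenyl)ethan-1-one; 7 ethyl acetate
Product: 9 5,6,7,8-tetramethoxy-2-methyl-4H-chromen-4-one, via beta-diketone 8 (not isolated)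
Conditions: NaH, THF, 65 °C; then AcOH, conc. HCl, 60 °C (same flask)
Reagents that add atoms: none
Why: Crossed Claisen condensation of the ketone enolate with ethyl acetate and acid-catalysed cyclodehydration of the beta-diketone (phenol oxygen onto the distal carbonyl, then loss of water) is the classical 2-methylchromone synthesis, and the brief mild acid treatment should not touch the 5-methoxy group.

Step 4
Reactants: 9 5,6,7,8-tetramethoxy-2-methyl-4H-chromen-4-one
Product: 10 2-[(E)-2-(dimethylamino)ethenyl]-5,6,7,8-tetramethoxy-4H-chromen-4-one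
Conditions: Me2NCH(OMe)2, DMF, 120 °C
Reagents that add atoms: N,N-dimethylformamide dimethyl acetal, COC(OC)N(C)C
Why: The 2-methyl group is the vinylogous alpha-position of the pyranone carbonyl and condenses with the amide acetal with loss of two molecules of methanol, an enamine formation established for 2-methylchromones that gives the E isomer.

Step 5
Reactants: 10 2-[(E)-2-(dimethylamino)ethenyl]-5,6,7,8-tetramethoxy-4H-chromen-4-one
Product: 12 2-(5,6,7,8-tetramethoxy-4-oxo-4H-chromen-2-yl)propanedial, via vinamidinium chloride 11 (not isolated)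
Conditions: [Me2N=CHCl]Cl, CH2Cl2, 0 °C to rt; then 1 M aq. NaOH, THF, rt to 40 °C; aq. HCl to pH 3
Reagents that add atoms: (chloromethylene)dimethyliminium chloride, C[N+](C)=CCl.[Cl-]; water, O
Why: Vilsmeier-Haack-Arnold formylation of an enamine at its beta-carbon gives a vinamidinium salt whose two iminium termini are hydrolysed by dilute alkali, the standard access to 2-substituted malonaldehydes; the preformed chloroiminium salt keeps free POCl3 away from the pyranone oxygen, ring A has no free position, and the malonaldehyde enolate formed in base should resist further attack by hydroxide.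

Step 6
Reactants: 13 1,3-dimethoxypropan-2-ol
Product: 14 1,3-dimethoxypropan-2-one
Conditions: (COCl)2, DMSO, CH2Cl2, −78 °C; Et3N, −78 °C to rt; filtration, distillation
Reagents that add atoms: none
Why: Swern oxidation of a secondary alcohol to the ketone, chosen because its non-aqueous work-up suits a water-miscible and volatile product.

Step 7
Reactants: 12 2-(5,6,7,8-tetramethoxy-4-oxo-4H-chromen-2-yl)propanedial; 14 1,3-dimethoxypropan-2-one
Product: 17 2-(4-hydroxy-3,5-dimethoxyphenyl)-5,6,7,8-tetramethoxy-4H-chromen-4-one, via piperidine vinamidinium acetate 15 (not isolated), via open-chain aminodienone 16 (not isolated)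
Conditions: 14 (3 equiv), piperidine (2.2 equiv), AcOH (4 equiv), EtOH, 4 Å molecular sieves, 80 °C; aq. HCl to pH 4
Reagents that add atoms: none
Why: Piperidinium acetate should convert the dialdehyde into vinamidinium salt 15, whose iminium carbon is attacked by the enol of 14 in a Mannich-type addition; beta-elimination of piperidine then gives aminodienone 16 with the C2'-C3' bond in place. Enolisation of 16 toward its remaining methoxymethylene group and attack on the second iminium carbon closes ring B in a 6-(enolendo)-exo-trig step that makes the C5'-C6' bond (equivalent to a disrotatory 6π closure of the aminotrienol tautomer). Loss of piperidine and tautomerisation of the dienone to the phenol follow, driven by aromatisation. The closest known reaction type is the (3+3) phenol synthesis from sodium nitromalonaldehyde or 2-substituted vinamidinium salts and ketones with two alpha-methylene groups, with the electron-poor chromon-2-yl group in the role of the nitro group. No stereocentre is formed. The step needs C-C bond formation at the two formyl-derived carbons and not amine or enol attack at C2 of ring C; the fully substituted, donor-conjugated C2 and the buffered medium should secure this, and the mirror symmetry of both partners leaves no question of orientation.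

**Compound list**

1 | 1,2,3,4-tetramethoxybenzene | COc1ccc(OC)c(OC)c1OC | starting material
2 | (2,3,4,5-tetramethoxyphenyl)lithium | [Li]c1cc(OC)c(OC)c(OC)c1OC | intermediate
3 | dimethyl (2,3,4,5-tetramethoxyphenyl)boronate | COB(OC)c1cc(OC)c(OC)c(OC)c1OC | intermediate
4 | 2,3,4,5-tetramethoxyphenol | COc1cc(O)c(OC)c(OC)c1OC | intermediate
5 | difluoroboron chelate of 6 (BF2 bridging the phenolate oxygen and the acetyl oxygen) | CC1=[O+][B-](F)(F)Oc2c(OC)c(OC)c(OC)c(OC)c12 | intermediate
6 | 1-(2-hydroxy-3,4,5,6-tetramethoxyphenyl)ethan-1-one | CC(=O)c1c(O)c(OC)c(OC)c(OC)c1OC | intermediate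
7 | ethyl acetate | CCOC(C)=O | starting material
8 | 1-(2-hydroxy-3,4,5,6-tetramethoxyphenyl)butane-1,3-dione | CC(=O)CC(=O)c1c(O)c(OC)c(OC)c(OC)c1OC | intermediate
9 | 5,6,7,8-tetramethoxy-2-methyl-4H-chromen-4-one | Cc1cc(=O)c2c(OC)c(OC)c(OC)c(OC)c2o1 | intermediate
10 | 2-[(E)-2-(dimethylamino)ethenyl]-5,6,7,8-tetramethoxy-4H-chromen-4-one | CN(C)/C=C/c1cc(=O)c2c(OC)c(OC)c(OC)c(OC)c2o1 | intermediate
11 | N-[3-(dimethylamino)-2-(5,6,7,8-tetramethoxy-4-oxo-4H-chromen-2-yl)prop-2-en-1-ylidene]-N-methylmethanaminium chloride | C[N+](C)=C/C(=C/N(C)C)c1cc(=O)c2c(OC)c(OC)c(OC)c(OC)c2o1.[Cl-] | intermediate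
12 | 2-(5,6,7,8-tetramethoxy-4-oxo-4H-chromen-2-yl)propanedial (expected as its enol) | O=CC(C=O)c1cc(=O)c2c(OC)c(OC)c(OC)c(OC)c2o1 | intermediate
13 | 1,3-dimethoxypropan-2-ol | COCC(O)COC | starting material
14 | 1,3-dimethoxypropan-2-one | COCC(=O)COC | intermediate
15 | 1-[3-(piperidin-1-yl)-2-(5,6,7,8-tetramethoxy-4-oxo-4H-chromen-2-yl)prop-2-en-1-ylidene]piperidin-1-ium acetate | [N+]1(CCCCC1)=C/C(=C/N1CCCCC1)c1cc(=O)c2c(OC)c(OC)c(OC)c(OC)c2o1.CC(=O)[O-] | intermediate
16 | (3E,5Z)-1,3-dimethoxy-6-(piperidin-1-yl)-5-(5,6,7,8-tetramethoxy-4-oxo-4H-chromen-2-yl)hexa-3,5-dien-2-one | COCC(=O)/C(OC)=C\C(=C\N1CCCCC1)c1cc(=O)c2c(OC)c(OC)c(OC)c(OC)c2o1 | intermediate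
17 | 2-(4-hydroxy-3,5-dimethoxyphenyl)-5,6,7,8-tetramethoxy-4H-chromen-4-one (4'-hydroxy-3',5,5',6,7,8-hexamethoxyflavone) | COc1cc(-c2cc(=O)c3c(OC)c(OC)c(OC)c(OC)c3o2)cc(OC)c1O | target

**Count**

Total steps: 7. Longest linear sequence: 6 steps (steps 1 to 5 and step 7, from 1 to 17); step 6 is a one-step side branch.

**Steps most likely to fail**

Step 7. The double condensation may be outrun by self-aldolisation of the ketone or by conjugate attack of piperidine at C2 with opening of ring C, or it may stall after the first C-C bond. The fallback brings ring B in ready-made by a Baker-Venkataraman sequence and sets out from 6. Acylation of the phenol in pyridine with 4-(benzyloxy)-3,5-dimethoxybenzoyl chloride F1 (from the commercial acid with (COCl)2 and catalytic DMF) should give 2-acetyl-3,4,5,6-tetramethoxyphenyl 4-(benzyloxy)-3,5-dimethoxybenzoate F2. KOH in pyridine at 50 °C should shift the aroyl group to carbon and give 1-[4-(benzyloxy)-3,5-dimethoxyphenyl]-3-(2-hydroxy-3,4,5,6-tetramethoxyphenyl)propane-1,3-dione F3. AcOH with catalytic H2SO4 should close ring C to 2-[4-(benzyloxy)-3,5-dimethoxyphenyl]-5,6,7,8-tetramethoxy-4H-chromen-4-one F4. Hydrogenolysis (H2, Pd/C, EtOAc) removes the benzyl group, and the sequence comes back to the route at 17.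

Step 5. Electrophilic attack may go to C3 of ring C, the vinylogous end of the dienamine, or to the carbonyl oxygen, and hydroxide may open the pyranone ring during hydrolysis. The fallback carries both aldehyde carbons in from the start as a protected 1,3-diol, so that no formylation is needed, and sets out from 6. Esterification with commercial 2,2-dimethyl-1,3-dioxane-5-carboxylic acid (DCC, DMAP, CH2Cl2) should give 2-acetyl-3,4,5,6-tetramethoxyphenyl 2,2-dimethyl-1,3-dioxane-5-carboxylate F5. KOtBu in THF should effect the Baker-Venkataraman acyl shift to 1-(2,2-dimethyl-1,3-dioxan-5-yl)-3-(2-hydroxy-3,4,5,6-tetramethoxyphenyl)propane-1,3-dione F6. Aqueous HCl in MeOH should close ring C and remove the acetonide to give 2-(1,3-dihydroxypropan-2-yl)-5,6,7,8-tetramethoxy-4H-chromen-4-one F7. Dess-Martin periodinane (NaHCO3, CH2Cl2) then oxidises both primary alcohols, and the sequence comes back to the route at 12.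

Step 4. Condensation at the weakly acidic 2-methyl group may stall, and the push-pull enamine may decompose on long heating. The fallback oxidises the methyl group instead of condensing it and sets out from 9. SeO2 in refluxing dioxane should give 5,6,7,8-tetramethoxy-4-oxo-4H-chromene-2-carbaldehyde F8. Wittig reaction with Ph3P=CHOMe (from (methoxymethyl)triphenylphosphonium chloride and KOtBu, THF, 0 °C) should give the enol ether 2-[(E)-2-methoxyethenyl]-5,6,7,8-tetramethoxy-4H-chromen-4-one F9, the Z isomer serving equally. The chloroiminium salt of step 5 should formylate the enol ether at its beta-carbon to N-[3-methoxy-2-(5,6,7,8-tetramethoxy-4-oxo-4H-chromen-2-yl)prop-2-en-1-ylidene]-N-methylmethanaminium chloride F10, which is not isolated. The dilute NaOH hydrolysis of step 5 then gives the dialdehyde, and the sequence comes back to the route at 12.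

**Further compounds**

F1 | step 7 | 4-(benzyloxy)-3,5-dimethoxybenzoyl chloride | COc1cc(C(Cl)=O)cc(OC)c1OCc1ccccc1
F2 | step 7 | 2-acetyl-3,4,5,6-tetramethoxyphenyl 4-(benzyloxy)-3,5-dimethoxybenzoate | CC(=O)c1c(OC(=O)c2cc(OC)c(OCc3ccccc3)c(OC)c2)c(OC)c(OC)c(OC)c1OC
F3 | step 7 | 1-[4-(benzyloxy)-3,5-dimethoxyphenyl]-3-(2-hydroxy-3,4,5,6-tetramethoxyphenyl)propane-1,3-dione | COc1cc(C(=O)CC(=O)c2c(O)c(OC)c(OC)c(OC)c2OC)cc(OC)c1OCc1ccccc1
F4 | step 7 | 2-[4-(benzyloxy)-3,5-dimethoxyphenyl]-5,6,7,8-tetramethoxy-4H-chromen-4-one | COc1cc(-c2cc(=O)c3c(OC)c(OC)c(OC)c(OC)c3o2)cc(OC)c1OCc1ccccc1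
F5 | step 5 | 2-acetyl-3,4,5,6-tetramethoxyphenyl 2,2-dimethyl-1,3-dioxane-5-carboxylate | CC(=O)c1c(OC(=O)C2COC(C)(C)OC2)c(OC)c(OC)c(OC)c1OC
F6 | step 5 | 1-(2,2-dimethyl-1,3-dioxan-5-yl)-3-(2-hydroxy-3,4,5,6-tetramethoxyphenyl)propane-1,3-dione | CC1(C)OCC(C(=O)CC(=O)c2c(O)c(OC)c(OC)c(OC)c2OC)CO1
F7 | step 5 | 2-(1,3-dihydroxypropan-2-yl)-5,6,7,8-tetramethoxy-4H-chromen-4-one | OCC(CO)c1cc(=O)c2c(OC)c(OC)c(OC)c(OC)c2o1
F8 | step 4 | 5,6,7,8-tetramethoxy-4-oxo-4H-chromene-2-carbaldehyde | O=Cc1cc(=O)c2c(OC)c(OC)c(OC)c(OC)c2o1
F9 | step 4 | 2-[(E)-2-methoxyethenyl]-5,6,7,8-tetramethoxy-4H-chromen-4-one | CO/C=C/c1cc(=O)c2c(OC)c(OC)c(OC)c(OC)c2o1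
F10 | step 4 | N-[3-methoxy-2-(5,6,7,8-tetramethoxy-4-oxo-4H-chromen-2-yl)prop-2-en-1-ylidene]-N-methylmethanaminium chloride | CO/C=C(/C=[N+](C)C)c1cc(=O)c2c(OC)c(OC)c(OC)c(OC)c2o1.[Cl-]
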